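Everything rests on cutting ring D of the dihydrobenzofuran (C3a′, C4′, C5′, C6′, C7′, C7a′), a 1,2,3,5-tetrasubstituted benzene whose fused O1′–C2′–C3′ bridge maps onto the tether of a 1,6-diyne, into three alkynes. One ruthenium-catalysed [2+2+2] cycloaddition of an ynol-ether diyne with benzyloxyacetylene forms C3a′–C7a′, C4′–C5′ and C6′–C7′, closing ring D and the dihydrofuran together. The precursor already holds all six stereocentres: a 2,3-cis-3,4-cis-4,5-trans triaryl oxolane carrying the internal alkyne at C3 and an anti C2′/C3′ diaryl unit ending in a terminal ynol ether. All phenols travel as benzyl ethers so that the last step is a neutral hydrogenolysis.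

Key step: step 17

Assumption: Lewis-acid dealkylation of methyl or ethyl aryl ethers would endanger the bis-benzylic oxolane and the benzylic C2′–O1′ bond, so every phenol, including the C6′ oxygen delivered by the alkyne partner, is carried as a benzyl ether.
Assumption: benzyl ethynyl ether is not a stock chemical and is made in step 16; the other numbered starting materials are commercial.
Notation: ArP = 4-(benzyloxy)phenyl; ArR = 3,5-bis(benzyloxy)phenyl; oxolane atoms are O1, C2 to C5 (C3 bears the alkyne, C4 bears ArR); Ox = (2S,3S,4R,5S)-4-ArR-2,5-di-ArP-oxolan-3-yl; benzofuran atoms are primed.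

Step 1
Reactants: 1 3,5-bis(benzyloxy)benzaldehyde
Product: 2 1,3-bis(benzyloxy)-5-ethenylbenzene
Conditions: Ph3PCH3Br, KOtBu, THF, 0 °C to rt
Reagents that add atoms: methyltriphenylphosphonium bromide, C[P+](c1ccccc1)(c1ccccc1)c1ccccc1.[Br-]
Why: Wittig methylenation of a non-enolisable aryl aldehyde with the unstabilised ylide is routine and creates no stereocentre.

Step 2
Reactants: 2 1,3-bis(benzyloxy)-5-ethenylbenzene; 3 allylboronic acid pinacol ester
Product: 4 2-[(2E)-3-ArR-prop-2-en-1-yl]-4,4,5,5-tetramethyl-1,3,2-dioxaborolane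
Conditions: second-generation Grubbs catalyst RuCl2(=CHPh)(PCy3)(H2IMes) (3 mol%), 3 (3 equiv), CH2Cl2, 40 °C
Reagents that add atoms: none
Why: Olefin cross-metathesis of a styrene with an allylboronate should give the conjugated E-alkene under thermodynamic control with loss of ethene, and this E geometry is what later becomes the anti C4/C5 relationship.

Step 3
Reactants: 4 2-[(2E)-3-ArR-prop-2-en-1-yl]-4,4,5,5-tetramethyl-1,3,2-dioxaborolane; 5 4-(benzyloxy)benzaldehyde
Product: 6 (1S,2R)-2-ArR-1-ArP-but-3-en-1-ol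
Conditions: (S)-TRIP phosphoric acid (5 mol%), 4 Å molecular sieves, toluene, −30 °C; aqueous NaHCO3 work-up
Reagents that add atoms: none
Why: Brønsted-acid-catalysed allylboration through a closed chair transition state turns the E geometry into the anti relationship, while the (S)-phosphoric acid should direct addition to the Si face of the aldehyde, setting C5 as S and C4 as R.

Step 4
Reactants: 6 (1S,2R)-2-ArR-1-ArP-but-3-en-1-ol
Product: 8 (1S,2R)-2-ArR-1-ArP-butane-1,4-diol, via bis(9-BBN) adduct 7 (not isolated)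
Conditions: 9-BBN (2.5 equiv), THF, 0 °C to rt; then NaOH, H2O2, H2O, 0 °C
Reagents that add atoms: hydrogen peroxide, OO
Why: Anti-Markovnikov hydroboration–oxidation of the monosubstituted alkene puts the hydroxyl on the terminal carbon (future C2) without touching the two stereocentres.

Step 5
Reactants: 8 (1S,2R)-2-ArR-1-ArP-butane-1,4-diol
Product: 10 (4R,5S)-4-ArR-5-ArP-oxolan-2-one, via lactol 9 (not isolated)
Conditions: TEMPO (20 mol%), PhI(OAc)2 (2.5 equiv), CH2Cl2, rt
Reagents that add atoms: none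
Why: Oxoammonium oxidation is selective for the primary alcohol, the hydroxy aldehyde closes to the five-membered lactol and is oxidised on to the γ-lactone (oxidative lactonisation), leaving C4 and C5 unchanged.

Step 6
Reactants: 10 (4R,5S)-4-ArR-5-ArP-oxolan-2-one
Product: 13 (3R,4R,5S)-4-ArR-5-ArP-3-[(tert-butyldimethylsilyloxy)methyl]oxolan-2-one, via lithium enolate 11 (not isolated), via hydroxymethyl lactone 12 (not isolated)
Conditions: LiN(iPr)2, THF, −78 °C; CH2O (gas), −78 to −40 °C; NH4Cl; crude alcohol: TBSCl, imidazole, DMF, rt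
Reagents that add atoms: formaldehyde, C=O; tert-butyl(chloro)dimethylsilane, CC(C)(C)[Si](C)(C)Cl
Why: Aldol hydroxymethylation of the lactone enolate, expected anti to the C4 aryl group, followed by silylation installs the one-carbon handle at C3, and the C3 configuration formed here does not matter because step 7 resets it.

Step 7
Reactants: 13 (3R,4R,5S)-4-ArR-5-ArP-3-[(tert-butyldimethylsilyloxy)methyl]oxolan-2-one
Product: 15 (3S,4R,5S)-4-ArR-5-ArP-3-[(tert-butyldimethylsilyloxy)methyl]oxolan-2-one, via lithium enolate 14 (not isolated)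
Conditions: LiN(iPr)2 (1.2 equiv), THF, −78 °C; 2,6-di-tert-butyl-4-methylphenol (3 equiv), −78 °C; NH4Cl
Reagents that add atoms: none
Why: Kinetic protonation of the planar lactone enolate by a hindered phenol should occur on the face opposite the adjacent C4 aryl group, which pushes the silyloxymethyl group cis to that aryl group (3S), and any recovered trans isomer can be resubmitted.

Step 8
Reactants: 15 (3S,4R,5S)-4-ArR-5-ArP-3-[(tert-butyldimethylsilyloxy)methyl]oxolan-2-one; 16 1-(benzyloxy)-4-bromobenzene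
Product: 18 (3S,4R,5S)-4-ArR-2,5-di-ArP-3-[(tert-butyldimethylsilyloxy)methyl]oxolan-2-ol, via aryllithium 17 (not isolated)
Conditions: 16, n-BuLi, THF, −78 °C; then 15, −78 °C; NH4Cl
Reagents that add atoms: none
Why: Bromine–lithium exchange and 1,2-addition of the aryllithium to the lactone carbonyl stop at the lithium lactolate at −78 °C, giving the hemiketal (both C2 epimers, in equilibrium with the hydroxy ketone) without disturbing C3 to C5.

Step 9
Reactants: 18 (3S,4R,5S)-4-ArR-2,5-di-ArP-3-[(tert-butyldimethylsilyloxy)methyl]oxolan-2-ol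
Product: 20 [(2S,3S,4R,5S)-4-ArR-2,5-di-ArP-oxolan-3-yl]methanol, via oxolane silyl ether 19 (not isolated)
Conditions: Et3SiH (5 equiv), BF3·OEt2 (2 equiv), CH2Cl2, −78 °C; Et3N, −78 °C; then Bu4NF, THF, 0 °C
Reagents that add atoms: none
Why: Ionic hydrogenation of the hemiketal goes through the 2-aryl oxocarbenium ion in the envelope that keeps the C3 substituent pseudoaxial (away from the C2 aryl group) and the C4 and C5 aryl groups pseudoequatorial, so inside attack delivers hydride anti to the C3 and C4 substituents and sets C2 as S with its aryl group cis to both, the low temperature preventing acid epimerisation at C2 or C3 before fluoride frees the primary alcohol.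

Step 10
Reactants: 20 [(2S,3S,4R,5S)-4-ArR-2,5-di-ArP-oxolan-3-yl]methanol
Product: 21 (2S,3R,4R,5S)-4-ArR-2,5-di-ArP-oxolane-3-carbaldehyde
Conditions: Dess–Martin periodinane, NaHCO3, CH2Cl2, 0 °C; used crude at once
Reagents that add atoms: none
Why: Buffered Dess–Martin oxidation gives the aldehyde under non-basic conditions, so the epimerisable all-cis C3 centre should survive (the descriptor changes to R only because the formyl group outranks C2).

Step 11
Reactants: 21 (2S,3R,4R,5S)-4-ArR-2,5-di-ArP-oxolane-3-carbaldehyde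
Product: 22 (2S,3S,4R,5S)-4-ArR-2,5-di-ArP-3-ethynyloxolane
Conditions: Me3SiCHN2, n-BuLi, THF, −78 °C; 21, −78 °C to rt
Reagents that add atoms: (trimethylsilyl)diazomethane, C[Si](C)(C)C=[N+]=[N-]
Why: The Colvin rearrangement (addition of lithiated trimethylsilyldiazomethane, Peterson-type elimination and 1,2-hydrogen shift of the alkylidene carbene) gives the terminal alkyne at a temperature where carbonyl addition should outrun enolisation at C3.

Step 12
Reactants: 22 (2S,3S,4R,5S)-4-ArR-2,5-di-ArP-3-ethynyloxolane; 1 3,5-bis(benzyloxy)benzaldehyde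
Product: 23 (1S)-1-ArR-3-Ox-prop-2-yn-1-ol
Conditions: Me2Zn (3 equiv), (R,R)-ProPhenol (20 mol%), Ph3P=O (40 mol%), toluene, 0 °C; 1 (1.5 equiv), 4 °C; NH4Cl
Reagents that add atoms: none
Why: Dinuclear-zinc ProPhenol-catalysed asymmetric alkynylation of an aromatic aldehyde is reagent-controlled because the oxolane centres are remote, and the ligand hand (expected (R,R), otherwise its mirror image) is the one that delivers the alkynyl group to the Re face to give the S carbinol.

Step 13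
Reactants: 23 (1S)-1-ArR-3-Ox-prop-2-yn-1-ol
Product: 24 (1S)-1-ArR-3-Ox-prop-2-yn-1-yl methyl carbonate
Conditions: ClCO2Me, pyridine, DMAP (10 mol%), CH2Cl2, 0 °C
Reagents that add atoms: methyl chloroformate, COC(Cl)=O
Why: O-acylation of the secondary propargylic alcohol gives a storable carbonate leaving group with retention at the carbinol carbon.

Step 14
Reactants: 24 (1S)-1-ArR-3-Ox-prop-2-yn-1-yl methyl carbonate; 5 4-(benzyloxy)benzaldehyde
Product: 26 (1R,2R)-2-ArR-1-ArP-4-Ox-but-3-yn-1-ol, via ethyl allenylzinc 25 (not isolated)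
Conditions: Pd(PPh3)4 (5 mol%), Et2Zn (3 equiv), 5 (1.5 equiv), THF, −20 °C; NH4Cl
Reagents that add atoms: none
Why: Zerovalent palladium ionises the carbonate in an anti SN2′ sense to an allenylpalladium species, exchange with Et2Zn gives the configurationally defined allenylzinc, and its SE2′ addition to the Re face of the aldehyde through a closed six-membered transition state forms C2′–C3′ on the face opposite the departed carbonate (C3′ R from the 1S carbonate) with the anti C2′ R carbinol favoured because the aldehyde aryl group stays away from the C3′ aryl group.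

Step 15
Reactants: 26 (1R,2R)-2-ArR-1-ArP-4-Ox-but-3-yn-1-ol; 27 trichloroethylene
Product: 30 (2S,3S,4R,5S)-3-[(3R,4R)-3-ArR-4-ArP-4-(ethynyloxy)but-1-yn-1-yl]-4-ArR-2,5-di-ArP-oxolane, via dichlorovinyl ether 28 (not isolated), via lithium alkynyl ether 29 (not isolated)
Conditions: KH (2 equiv), THF, 0 °C; 27 (1.1 equiv), 0 °C to rt; n-BuLi (2.4 equiv), −78 to −40 °C; MeOH, −78 °C; cold NaHCO3 work-up, Et3N-deactivated silica, used within hours
Reagents that add atoms: none
Why: In this trichloroethylene-based ynol ether synthesis the potassium alkoxide adds to dichloroacetylene generated in situ to give the (E)-1,2-dichlorovinyl ether, which n-BuLi converts by dehydrochlorination and chlorine–lithium exchange into the lithium alkynyl ether that methanol protonates, none of these events touching C2′ or C3′.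

Step 16
Reactants: 31 benzyl alcohol; 27 trichloroethylene
Product: 34 benzyl ethynyl ether, via benzyl dichlorovinyl ether 32 (not isolated), via lithium benzyloxyacetylide 33 (not isolated)
Conditions: KH (2 equiv), THF, 0 °C; 27, 0 °C to rt; n-BuLi (2.4 equiv), −78 °C; MeOH, −78 °C; cold work-up, stored below 0 °C as a hexane solution
Reagents that add atoms: none
Why: The same trichloroethylene-based ynol ether synthesis on a primary alcohol gives the alkoxyacetylene partner, which can be handled below room temperature because its sigmatropic rearrangement needs heating.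

Step 17
Reactants: 30 (2S,3S,4R,5S)-3-[(3R,4R)-3-ArR-4-ArP-4-(ethynyloxy)but-1-yn-1-yl]-4-ArR-2,5-di-ArP-oxolane; 34 benzyl ethynyl ether
Product: 35 (2R,3R)-6-(benzyloxy)-3-ArR-2-ArP-4-Ox-2,3-dihydro-1-benzofuran
Conditions: Cp*RuCl(cod) (10 mol%), 34 (4 equiv), ClCH2CH2Cl, 20 °C, 30 added over 3 h, argon
Reagents that add atoms: none
Why: Oxidative cyclisation of the two tethered alkynes of 30 on the Cp*RuCl fragment gives a bicyclic ruthenacyclopentadiene in which C3a′–C7a′ and hence the five-membered O1′–C2′–C3′–C3a′–C7a′ ring already exist, and insertion of 34 followed by reductive elimination forms C4′–C5′ and C6′–C7′ and releases ring D as an arene. The closest known reaction type is the Cp*RuCl(cod)-catalysed [2+2+2] cycloaddition of 1,6-diynes, heteroatom-tethered ones included, with terminal alkynes, which is meta-selective when one diyne terminus is substituted. The dihydrofuran ring closes by intramolecular oxidative coupling across the three-atom tether, which can only give the five-membered ring, and ring D closes by formal [4+2] union of the metallacycle with the third alkyne. No stereocentre is created, and the six existing sp3 centres, including C2′ and C3′ in the tether, are spectators, so the trans-2′,3′ relationship is simply carried through. The step needs regio- and chemoselectivity: the alkoxy-bearing carbon of 34 should bond to the unsubstituted terminus C7′ and its CH to the oxolane-bearing C4′, because the inserting alkyne keeps its substituent away from the hindered end of the metallacycle, which places oxygen at C6′, while excess 34 and slow addition of 30 hold back diyne dimerisation. Working at 20 °C keeps both benzylic ynol ethers below the temperature at which they rearrange.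

Step 18
Reactants: 35 (2R,3R)-6-(benzyloxy)-3-ArR-2-ArP-4-Ox-2,3-dihydro-1-benzofuran
Product: 36 (2R,3R)-3-(3,5-dihydroxyphenyl)-4-[(2S,3S,4R,5S)-4-(3,5-dihydroxyphenyl)-2,5-bis(4-hydroxyphenyl)oxolan-3-yl]-2-(4-hydroxyphenyl)-2,3-dihydro-1-benzofuran-6-ol
Conditions: H2 (1 atm), Pd(OH)2/C, EtOAc–MeOH, rt
Reagents that add atoms: none
Why: Hydrogenolysis of the eight primary benzyl aryl ethers on palladium should be much faster than cleavage of the hindered secondary benzylic C–O bonds of the oxolane and dihydrobenzofuran rings under neutral conditions, so the free octaphenol is released without acid and with all six stereocentres intact.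

Compound list
1 | 3,5-bis(benzyloxy)benzaldehyde | O=Cc1cc(OCc2ccccc2)cc(OCc2ccccc2)c1 | starting material
2 | 1,3-bis(benzyloxy)-5-ethenylbenzene | C=Cc1cc(OCc2ccccc2)cc(OCc2ccccc2)c1 | intermediate
3 | allylboronic acid pinacol ester | C=CCB1OC(C)(C)C(C)(C)O1 | starting material
4 | 2-[(2E)-3-ArR-prop-2-en-1-yl]-4,4,5,5-tetramethyl-1,3,2-dioxaborolane | CC1(C)OB(C/C=C/c2cc(OCc3ccccc3)cc(OCc3ccccc3)c2)OC1(C)C | intermediate
5 | 4-(benzyloxy)benzaldehyde | O=Cc1ccc(OCc2ccccc2)cc1 | starting material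
6 | (1S,2R)-2-ArR-1-ArP-but-3-en-1-ol | O[C@H](c1ccc(OCc2ccccc2)cc1)[C@@H](c1cc(OCc2ccccc2)cc(OCc2ccccc2)c1)C=C | intermediate
7 | bis(9-BBN) adduct of 6 (O-borinate and terminal C-borane) | O(B1C2CCCC1CCC2)[C@H](c1ccc(OCc2ccccc2)cc1)[C@@H](c1cc(OCc2ccccc2)cc(OCc2ccccc2)c1)CCB1C2CCCC1CCC2 | intermediate
8 | (1S,2R)-2-ArR-1-ArP-butane-1,4-diol | O[C@H](c1ccc(OCc2ccccc2)cc1)[C@@H](c1cc(OCc2ccccc2)cc(OCc2ccccc2)c1)CCO | intermediate
9 | (4R,5S)-4-ArR-5-ArP-oxolan-2-ol (lactol, both C2 epimers) | OC1O[C@H](c2ccc(OCc3ccccc3)cc2)[C@@H](c2cc(OCc3ccccc3)cc(OCc3ccccc3)c2)C1 | intermediate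
10 | (4R,5S)-4-ArR-5-ArP-oxolan-2-one | O=C1O[C@H](c2ccc(OCc3ccccc3)cc2)[C@@H](c2cc(OCc3ccccc3)cc(OCc3ccccc3)c2)C1 | intermediate
11 | lithium enolate of 10 | [Li]OC=1O[C@H](c2ccc(OCc3ccccc3)cc2)[C@@H](c2cc(OCc3ccccc3)cc(OCc3ccccc3)c2)C=1 | intermediate
12 | (3R,4R,5S)-4-ArR-5-ArP-3-(hydroxymethyl)oxolan-2-one | O=C1O[C@H](c2ccc(OCc3ccccc3)cc2)[C@@H](c2cc(OCc3ccccc3)cc(OCc3ccccc3)c2)[C@@H]1CO | intermediate
13 | (3R,4R,5S)-4-ArR-5-ArP-3-[(tert-butyldimethylsilyloxy)methyl]oxolan-2-one (3,4-trans) | O=C1O[C@H](c2ccc(OCc3ccccc3)cc2)[C@@H](c2cc(OCc3ccccc3)cc(OCc3ccccc3)c2)[C@@H]1CO[Si](C)(C)C(C)(C)C | intermediate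
14 | lithium enolate of 13 | [Li]OC=1O[C@H](c2ccc(OCc3ccccc3)cc2)[C@@H](c2cc(OCc3ccccc3)cc(OCc3ccccc3)c2)C=1CO[Si](C)(C)C(C)(C)C | intermediate
15 | (3S,4R,5S)-4-ArR-5-ArP-3-[(tert-butyldimethylsilyloxy)methyl]oxolan-2-one (3,4-cis) | O=C1O[C@H](c2ccc(OCc3ccccc3)cc2)[C@@H](c2cc(OCc3ccccc3)cc(OCc3ccccc3)c2)[C@H]1CO[Si](C)(C)C(C)(C)C | intermediate
16 | 1-(benzyloxy)-4-bromobenzene | Brc1ccc(OCc2ccccc2)cc1 | starting material
17 | [4-(benzyloxy)phenyl]lithium | [Li]c1ccc(OCc2ccccc2)cc1 | intermediate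
18 | (3S,4R,5S)-4-ArR-2,5-di-ArP-3-[(tert-butyldimethylsilyloxy)methyl]oxolan-2-ol (both C2 epimers) | OC1(c2ccc(OCc3ccccc3)cc2)O[C@H](c2ccc(OCc3ccccc3)cc2)[C@@H](c2cc(OCc3ccccc3)cc(OCc3ccccc3)c2)[C@H]1CO[Si](C)(C)C(C)(C)C | intermediate
19 | tert-butyldimethylsilyl ether of 20 | C(c1ccccc1)Oc1ccc([C@H]2O[C@H](c3ccc(OCc4ccccc4)cc3)[C@@H](c3cc(OCc4ccccc4)cc(OCc4ccccc4)c3)[C@H]2CO[Si](C)(C)C(C)(C)C)cc1 | intermediate
20 | [(2S,3S,4R,5S)-4-ArR-2,5-di-ArP-oxolan-3-yl]methanol | C(c1ccccc1)Oc1ccc([C@H]2O[C@H](c3ccc(OCc4ccccc4)cc3)[C@@H](c3cc(OCc4ccccc4)cc(OCc4ccccc4)c3)[C@H]2CO)cc1 | intermediate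
21 | (2S,3R,4R,5S)-4-ArR-2,5-di-ArP-oxolane-3-carbaldehyde | C(c1ccccc1)Oc1ccc([C@H]2O[C@H](c3ccc(OCc4ccccc4)cc3)[C@@H](c3cc(OCc4ccccc4)cc(OCc4ccccc4)c3)[C@H]2C=O)cc1 | intermediate
22 | (2S,3S,4R,5S)-4-ArR-2,5-di-ArP-3-ethynyloxolane | C(c1ccccc1)Oc1ccc([C@H]2O[C@H](c3ccc(OCc4ccccc4)cc3)[C@@H](c3cc(OCc4ccccc4)cc(OCc4ccccc4)c3)[C@H]2C#C)cc1 | intermediate
23 | (1S)-1-ArR-3-Ox-prop-2-yn-1-ol | C(c1ccccc1)Oc1ccc([C@H]2O[C@H](c3ccc(OCc4ccccc4)cc3)[C@@H](c3cc(OCc4ccccc4)cc(OCc4ccccc4)c3)[C@H]2C#C[C@@H](O)c2cc(OCc3ccccc3)cc(OCc3ccccc3)c2)cc1 | intermediate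
24 | (1S)-1-ArR-3-Ox-prop-2-yn-1-yl methyl carbonate | C(c1ccccc1)Oc1ccc([C@H]2O[C@H](c3ccc(OCc4ccccc4)cc3)[C@@H](c3cc(OCc4ccccc4)cc(OCc4ccccc4)c3)[C@H]2C#C[C@@H](OC(=O)OC)c2cc(OCc3ccccc3)cc(OCc3ccccc3)c2)cc1 | intermediate
25 | ethyl[(M)-3-ArR-1-[(3R)-Ox]-propa-1,2-dien-1-yl]zinc | CC[Zn]C([C@@H]1[C@H](c2cc(OCc3ccccc3)cc(OCc3ccccc3)c2)[C@@H](c2ccc(OCc3ccccc3)cc2)O[C@@H]1c1ccc(OCc2ccccc2)cc1)=[C@]=C([H])c1cc(OCc2ccccc2)cc(OCc2ccccc2)c1 | intermediate
26 | (1R,2R)-2-ArR-1-ArP-4-Ox-but-3-yn-1-ol | C(c1ccccc1)Oc1ccc([C@H]2O[C@H](c3ccc(OCc4ccccc4)cc3)[C@@H](c3cc(OCc4ccccc4)cc(OCc4ccccc4)c3)[C@H]2C#C[C@@H](c2cc(OCc3ccccc3)cc(OCc3ccccc3)c2)[C@H](c2ccc(OCc3ccccc3)cc2)O)cc1 | intermediate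
27 | trichloroethylene | ClC=C(Cl)Cl | starting material
28 | (E)-1,2-dichlorovinyl ether of 26 | C(c1ccccc1)Oc1ccc([C@H]2O[C@H](c3ccc(OCc4ccccc4)cc3)[C@@H](c3cc(OCc4ccccc4)cc(OCc4ccccc4)c3)[C@H]2C#C[C@@H](c2cc(OCc3ccccc3)cc(OCc3ccccc3)c2)[C@H](c2ccc(OCc3ccccc3)cc2)O/C(Cl)=C\Cl)cc1 | intermediate
29 | lithium acetylide of 30 (lithium alkynyl ether) | C(c1ccccc1)Oc1ccc([C@H]2O[C@H](c3ccc(OCc4ccccc4)cc3)[C@@H](c3cc(OCc4ccccc4)cc(OCc4ccccc4)c3)[C@H]2C#C[C@@H](c2cc(OCc3ccccc3)cc(OCc3ccccc3)c2)[C@H](c2ccc(OCc3ccccc3)cc2)OC#C[Li])cc1 | intermediate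
30 | (2S,3S,4R,5S)-3-[(3R,4R)-3-ArR-4-ArP-4-(ethynyloxy)but-1-yn-1-yl]-4-ArR-2,5-di-ArP-oxolane | C(c1ccccc1)Oc1ccc([C@H]2O[C@H](c3ccc(OCc4ccccc4)cc3)[C@@H](c3cc(OCc4ccccc4)cc(OCc4ccccc4)c3)[C@H]2C#C[C@@H](c2cc(OCc3ccccc3)cc(OCc3ccccc3)c2)[C@H](c2ccc(OCc3ccccc3)cc2)OC#C)cc1 | intermediate
31 | benzyl alcohol | OCc1ccccc1 | starting material
32 | benzyl (E)-1,2-dichlorovinyl ether | Cl/C=C(/Cl)OCc1ccccc1 | intermediate
33 | lithium (benzyloxy)acetylide | [Li]C#COCc1ccccc1 | intermediate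
34 | benzyl ethynyl ether | C#COCc1ccccc1 | intermediate
35 | (2R,3R)-6-(benzyloxy)-3-ArR-2-ArP-4-Ox-2,3-dihydro-1-benzofuran | C(c1ccccc1)Oc1ccc([C@H]2O[C@H](c3ccc(OCc4ccccc4)cc3)[C@@H](c3cc(OCc4ccccc4)cc(OCc4ccccc4)c3)[C@H]2c2cc(OCc3ccccc3)cc3c2[C@@H](c2cc(OCc4ccccc4)cc(OCc4ccccc4)c2)[C@H](c2ccc(OCc4ccccc4)cc2)O3)cc1 | intermediate
36 | (2R,3R)-3-(3,5-dihydroxyphenyl)-4-[(2S,3S,4R,5S)-4-(3,5-dihydroxyphenyl)-2,5-bis(4-hydroxyphenyl)oxolan-3-yl]-2-(4-hydroxyphenyl)-2,3-dihydro-1-benzofuran-6-ol | Oc1ccc([C@H]2O[C@H](c3ccc(O)cc3)[C@@H](c3cc(O)cc(O)c3)[C@H]2c2cc(O)cc3c2[C@@H](c2cc(O)cc(O)c2)[C@H](c2ccc(O)cc2)O3)cc1 | target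

Total steps: 18. Longest linear sequence: 17 (steps 1 to 15, 17 and 18); step 16 is a one-step side branch.

Steps most likely to fail:

The cycloaddition, step 17, carries the most risk. The alkoxyacetylene may be consumed by ruthenium (vinylidene formation, oligomerisation) or insert with poor regiocontrol, and the tethered ynol ether may decompose before it cyclises. As a fallback, diyne 30 is cyclotrimerised with the same catalyst but with ethynylboronic acid pinacol ester, an established partner for this catalyst, to give the 6′-(pinacolboryl) heptabenzyl ether F1. Oxidation (NaBO3·4H2O, THF–H2O, rt) gives the 6′-phenol heptabenzyl ether F2, and hydrogenolysis as in step 18 brings the route back at target 36.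

The allenylzinc addition, step 14, is second. The aryl-conjugated allenylpalladium or allenylzinc species may racemise before it is trapped, and the anti preference with an aromatic aldehyde may be modest, so C3′ and C2′ could both erode. As a fallback, carbonate 24 undergoes copper-catalysed anti SN2′ borylation (CuCl, Xantphos, KOtBu, B2pin2, THF, rt) to the isolable, configurationally stable allenylboronic ester F3. Heating F3 with aldehyde 5 (toluene, 60 °C) effects allenylboration through a closed transition state and gives, after work-up, alcohol 26, where the route is rejoined.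

The ynol ether formation, step 15, is third. The potassium alkoxide of 26 may fragment by retro-addition or lose the acidic C3′ proton, and the excess n-BuLi may attack the same position, scrambling C2′ and C3′. As a fallback, alcohol 26 is formylated (acetic formic anhydride, pyridine, 0 °C) to the formate F4, which is dichloro-olefinated (PPh3, CCl4, THF, 60 °C) to the 2,2-dichlorovinyl ether F5. n-BuLi (2.2 equiv, THF, −78 °C) then gives lithium alkynyl ether 29, where the route is rejoined before the methanol quench to 30.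

Further compounds
F1 | step 17 | (2R,3R)-3-ArR-2-ArP-4-Ox-6-(4,4,5,5-tetramethyl-1,3,2-dioxaborolan-2-yl)-2,3-dihydro-1-benzofuran | C(c1ccccc1)Oc1ccc([C@H]2O[C@H](c3ccc(OCc4ccccc4)cc3)[C@@H](c3cc(OCc4ccccc4)cc(OCc4ccccc4)c3)[C@H]2c2cc(B3OC(C)(C)C(C)(C)O3)cc3c2[C@@H](c2cc(OCc4ccccc4)cc(OCc4ccccc4)c2)[C@H](c2ccc(OCc4ccccc4)cc2)O3)cc1
F2 | step 17 | (2R,3R)-3-ArR-2-ArP-4-Ox-2,3-dihydro-1-benzofuran-6-ol | C(c1ccccc1)Oc1ccc([C@H]2O[C@H](c3ccc(OCc4ccccc4)cc3)[C@@H](c3cc(OCc4ccccc4)cc(OCc4ccccc4)c3)[C@H]2c2cc(O)cc3c2[C@@H](c2cc(OCc4ccccc4)cc(OCc4ccccc4)c2)[C@H](c2ccc(OCc4ccccc4)cc2)O3)cc1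
F3 | step 14 | 2-[3-ArR-1-Ox-propa-1,2-dien-1-yl]-4,4,5,5-tetramethyl-1,3,2-dioxaborolane (allene axis as in 25) | CC1(C)OB(C([C@@H]2[C@H](c3cc(OCc4ccccc4)cc(OCc4ccccc4)c3)[C@@H](c3ccc(OCc4ccccc4)cc3)O[C@@H]2c2ccc(OCc3ccccc3)cc2)=[C@]=C([H])c2cc(OCc3ccccc3)cc(OCc3ccccc3)c2)OC1(C)C
F4 | step 15 | (1R,2R)-2-ArR-1-ArP-4-Ox-but-3-yn-1-yl formate | C(c1ccccc1)Oc1ccc([C@H]2O[C@H](c3ccc(OCc4ccccc4)cc3)[C@@H](c3cc(OCc4ccccc4)cc(OCc4ccccc4)c3)[C@H]2C#C[C@@H](c2cc(OCc3ccccc3)cc(OCc3ccccc3)c2)[C@H](c2ccc(OCc3ccccc3)cc2)OC=O)cc1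
F5 | step 15 | 2,2-dichlorovinyl ether of 26 | C(c1ccccc1)Oc1ccc([C@H]2O[C@H](c3ccc(OCc4ccccc4)cc3)[C@@H](c3cc(OCc4ccccc4)cc(OCc4ccccc4)c3)[C@H]2C#C[C@@H](c2cc(OCc3ccccc3)cc(OCc3ccccc3)c2)[C@H](c2ccc(OCc3ccccc3)cc2)OC=C(Cl)Cl)cc1
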